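## Structural features

The target 12 is a 2,3-dihydro-1-benzofuran: a benzene ring fused to a five-membered ring O1–C2–C3–C3a–C7a. C2 (R) carries a 1-formylvinyl group (a 2-substituted acrolein) and C3 (R) carries an isovalerate. The two centres are adjacent and cis, so that C2–H and C3–H lie on the same face. A third stereocentre, the (S)-carbinol carbon C1′ of a 1-acetoxyethyl group, sits on C5, para to O1 and remote from the ring pair. The fragile points are these:
- the enal is a Michael acceptor;
- the C3 ester is anti to C2–H, so a base that removes C2–H, or a carbonyl group placed on C2, leads to loss of isovaleric acid and aromatisation to a benzofuran;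
- both esters are benzylic and their ionisation is assisted by O1 (ortho to C3a, para to C5), which excludes strong acid;
- a free phenol ortho to the C3–O ester would open an o-quinone methide channel.

Two different acyl groups sit on two secondary benzylic alcohols and must be told apart. The real difficulty is the enantiopure cis C2/C3 pair together with the remote carbinol, reached without eliminable intermediates. The key step exploits two features. In the 3-oxo oxidation state, C2–H lies between O1 and the C3 carbonyl (the enol is an aromatic 3-hydroxybenzofuran) and is configurationally labile. C3 and C1′ are both aryl carbinol carbons with the same spatial arrangement of O and H relative to the arene; the descriptors differ (R against S) only because C2 outranks C3a. One chiral hydride catalyst can therefore create both carbinols and resolve C2 dynamically.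

## Logic of the disconnections

12 ⇒ 11. The C=CH2 bond of the acrolein is cut. The enal is the most fragile function, so it is made last from the saturated aldehyde by adding one carbon. This removes the Michael acceptor from every earlier intermediate. The forward step must leave C2–H and both esters alone and must outrun β-elimination of O1 from the aldehyde.

11 ⇒ 9. The aldehyde C=O is traced back to the terminal C=C of an allyl group. An isolated alkene is inert to hydride-transfer catalysts and to acylation, and it cannot move into conjugation with a C3 ketone. The forward step is an oxidative cleavage that must select the alkene over the alkoxyarene.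

9 ⇒ 8 ⇒ 7. The two acyl C–O bonds are cut, the isovalerate first and the acetate second. This leads to a diol without protecting groups. The forward acetylation must choose the open C1′–OH over the C3–OH, which is flanked by the cis allyl group and the peri C4–H; the isovalerate then goes on the only remaining hydroxyl.

7 ⇒ 5 (key). The C3–H and C1′–H bonds are cut and the configuration of C2 is erased. Three stereocentres go back to a racemic diketone that has none fixed. The forward step needs one catalyst face that is correct for both carbonyls, and epimerisation at C2 faster than reduction of the wrong enantiomer.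

5 ⇒ 4. The C2–CH2 bond to the allyl group is cut and a carboxyl group is restored on C2. The allyl ester then serves both as the activating group for ring formation and as the carrier of the allyl group. The forward step needs C- over O-allylation and a single allyl transfer.

4 ⇒ 3. The C2–C3 bond is cut (Dieckmann). This opens the furanone ring to a salicylate ether. The forward step needs the aryloxyacetate enolate to attack the aryl ester in preference to any reaction at the acetyl group.

3 ⇒ 1 + 2. The O1–CH2 bond is cut, giving a commercial salicylate and a commercial α-bromo ester.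

## Other disconnections considered

Alternative 1: The first route that comes to mind cuts O1–C2 with the ring oxygen as nucleophile. The forward key step is closure of the free phenol of cis-vinyl epoxide A1 onto its allylic carbon with inversion, giving cis alcohol A2. Acylation would then give A3, and allylic oxidation of the isopropenyl methyl group (SeO2) would give 12. Grounds for preferring the chosen plan:
- The opening must be a clean inversion at an allylic, oxygen-activated carbon, where ionisation leads to the trans isomer and attack at the alkene terminus leads to a seven-membered ring.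
- A1 is an ortho-hydroxybenzylic epoxide and so a direct o-quinone methide precursor.
- A1 needs a geometrically pure Z-diene, epoxidised at one of two alkenes, and a protected phenol.
- Its three stereocentres come from two unrelated asymmetric operations.
- The chosen plan sets all three centres in one operation and never has a free phenol.

Alternative 2: O1–C2 of the target is traced back to a ring contraction of a 2,2-dimethylchroman. The forward key step is activation of the C3–OH of hydroxy ester A4 (from dihydroxylation of a chromene) as a sulfonate, followed by a 1,2-shift of O1 from C2 to C3 with inversion. Loss of a methyl proton would give A3 directly, with ring, cis pair and isopropenyl group formed at once. Grounds for preferring the chosen plan are stereoelectronic: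
- In the cis series, the conformer with the O1–C2 bond anti to the leaving group places the C4 ester pseudoaxial and syn to an axial C2 methyl group.
- The other conformer aligns C4–H and a C2 methyl group anti to the leaving group, so hydride shift, methyl shift and elimination compete with participation by a weakly nucleophilic aryl ether oxygen.
- A4 also requires a site-selective acylation of a cis diol, and C1′ must be set separately.

Alternative 3: The C2–C3 bond is cut. The forward key step is a Lewis-acid-promoted (BF3·OEt2) addition of the γ-aryloxyallylstannane unit of A5 to its own aldehyde group through the oxygen-bearing carbon. This would close the five-membered ring and create both ring stereocentres and the isopropenyl group, giving A2. Grounds for preferring the chosen plan: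
- Nothing in A5 controls the absolute configuration of the new pair, because C1′ is too remote.
- The cis/trans outcome of such cyclisations depends on ring size and promoter and cannot be argued securely for a five-membered ring.
- The enol ether stannane is labile and needs strongly basic chemistry for its preparation.
- An allylic oxidation is still required at the end.

Key step: step 4

Assumption: in step 4 the benzofuranone carbonyl of 5 is taken to be reduced before the 5-acetyl group, so that the intermediate in the flask is 6; the stereochemical outcome does not depend on this order.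

## Route

Step 1
Reactants: 1 methyl 5-acetyl-2-hydroxybenzoate; 2 prop-2-en-1-yl bromoacetate (allyl bromoacetate)
Product: 3 methyl 5-acetyl-2-[2-oxo-2-(prop-2-en-1-yloxy)ethoxy]benzoate
Conditions: K2CO3, DMF, 50 °C
Reagents that add atoms: none
Why: Williamson ether synthesis; the phenol, acidified by the para acetyl and ortho ester groups, is alkylated by the activated primary α-bromo ester (SN2), and no stereocentre is formed.

Step 2
Reactants: 3 methyl 5-acetyl-2-[2-oxo-2-(prop-2-en-1-yloxy)ethoxy]benzoate
Product: 4 prop-2-en-1-yl 5-acetyl-3-hydroxy-1-benzofuran-2-carboxylate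
Conditions: t-BuOK (1.2 equiv), THF, 0 °C; then 1 M HCl
Reagents that add atoms: none
Why: Dieckmann condensation; the aryloxyacetate enolate attacks the aryl methyl ester (five-membered ring), and the reaction is driven by the stabilised enolate of the product, which is isolated as the aromatic enol, while enolisation of the acetyl group is reversible and unproductive.

Step 3
Reactants: 4 prop-2-en-1-yl 5-acetyl-3-hydroxy-1-benzofuran-2-carboxylate
Product: 5 (±)-5-acetyl-2-(prop-2-en-1-yl)-1-benzofuran-3(2H)-one
Conditions: Pd(PPh3)4 (5 mol%), toluene, 50 °C
Reagents that add atoms: none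
Why: Tsuji decarboxylative allylation; zerovalent palladium ionises the allyl ester to a π-allyl complex, the β-keto carboxylate loses CO2, and the soft benzofuranone enolate is allylated at C2, while any 3-allyloxybenzofuran from O-attack can re-ionise and is funnelled to the C-allyl ketone; the racemic product is what step 4 requires.

Step 4
Reactants: 5 (±)-5-acetyl-2-(prop-2-en-1-yl)-1-benzofuran-3(2H)-one
Product: 7 (2R,3R)-5-[(1S)-1-hydroxyethyl]-2-(prop-2-en-1-yl)-2,3-dihydro-1-benzofuran-3-ol, via hydroxy ketone 6 (not isolated)
Conditions: RuCl(p-cymene)[(S,S)-TsDPEN] (2 mol%), HCO2H/Et3N (5:2), EtOAc, 40 °C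
Reagents that add atoms: none
Why: Asymmetric transfer hydrogenation by the Ru–H/N–H form of RuCl(p-cymene)[(S,S)-TsDPEN] (outer-sphere, concerted delivery of hydride and proton, each reduction made irreversible by loss of CO2) is combined with dynamic kinetic resolution, the closest known reaction types being the reduction of aryl methyl ketones and the cis-selective dynamic reduction of 2-substituted benzofuran-3(2H)-ones and indanones. No ring is closed. C1′ is set as (S) by the catalyst, which places the aryl group under the η6-arene (CH/π contact) as with acetophenone. C3 is set by the same facial rule, the fused arene playing the aryl role, and receives the descriptor (R) only because C2 outranks C3a. C2 is set by dynamic kinetic resolution: the enantiomers of 5 interconvert through the aromatic enol (a 3-hydroxybenzofuran) under Et3N, and the catalyst reduces fast only the (2R)-ketone, in which the allyl group lies anti to the incoming hydride, so that OH and allyl end up cis. The step needs epimerisation at C2 to outrun reduction of the (2S)-ketone, which the acidity of C2–H between O1 and the carbonyl should secure, and it needs selectivity for C=O over C=C, which the outer-sphere mechanism should secure; the allyl double bond is not conjugated and has no low-energy path into conjugation with the ketone. Because two catalyst-controlled events act on one molecule, most stereochemical error should appear as separable diastereomers and not as the enantiomer.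

Step 5
Reactants: 7 (2R,3R)-5-[(1S)-1-hydroxyethyl]-2-(prop-2-en-1-yl)-2,3-dihydro-1-benzofuran-3-ol
Product: 8 (1S)-1-[(2R,3R)-3-hydroxy-2-(prop-2-en-1-yl)-2,3-dihydro-1-benzofuran-5-yl]ethyl acetate
Conditions: Ac2O (1.05 equiv), Et3N, DMAP (2 mol%), CH2Cl2, −40 °C
Reagents that add atoms: acetic anhydride, CC(=O)OC(C)=O
Why: Site-selective nucleophilic-catalysed acylation; the open 1-arylethanol hydroxyl should react well before the ring hydroxyl, which is shielded by the cis allyl group on C2 and the peri C4–H; no stereocentre is touched.

Step 6
Reactants: 8 (1S)-1-[(2R,3R)-3-hydroxy-2-(prop-2-en-1-yl)-2,3-dihydro-1-benzofuran-5-yl]ethyl acetate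
Product: 9 (2R,3R)-5-[(1S)-1-(acetyloxy)ethyl]-2-(prop-2-en-1-yl)-2,3-dihydro-1-benzofuran-3-yl 3-methylbutanoate
Conditions: 3-methylbutanoic anhydride, Et3N, DMAP (cat.), CH2Cl2, 0 °C to rt
Reagents that add atoms: 3-methylbutanoic anhydride, CC(C)CC(=O)OC(=O)CC(C)C
Why: DMAP-catalysed esterification of the only remaining hydroxyl with retention at C3; C2–H carries no acidifying group at this stage, so the base cannot trigger elimination to a benzofuran.

Step 7
Reactants: 9 (2R,3R)-5-[(1S)-1-(acetyloxy)ethyl]-2-(prop-2-en-1-yl)-2,3-dihydro-1-benzofuran-3-yl 3-methylbutanoate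
Product: 11 (2R,3R)-5-[(1S)-1-(acetyloxy)ethyl]-2-(2-oxoethyl)-2,3-dihydro-1-benzofuran-3-yl 3-methylbutanoate, via ozonide 10 (not isolated)
Conditions: O3, CH2Cl2, −78 °C (stopped at the first excess of ozone); then PPh3, −78 °C to rt
Reagents that add atoms: ozone, [O-][O+]=O
Why: Ozonolysis with reductive work-up; the terminal alkene reacts far faster than the mono-alkoxy arene, and the neutral conditions leave both benzylic esters and the stereocentres untouched.

Step 8
Reactants: 11 (2R,3R)-5-[(1S)-1-(acetyloxy)ethyl]-2-(2-oxoethyl)-2,3-dihydro-1-benzofuran-3-yl 3-methylbutanoate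
Product: 12 (2R,3R)-5-[(1S)-1-(acetyloxy)ethyl]-2-(3-oxoprop-1-en-2-yl)-2,3-dihydro-1-benzofuran-3-yl 3-methylbutanoate (target)
Conditions: 37% aq. HCHO, pyrrolidine (10 mol%), propanoic acid (10 mol%), i-PrOH, 45 °C
Reagents that add atoms: formaldehyde, C=O
Why: Organocatalytic α-methylenation of an aldehyde (Mannich condensation: enamine addition to the formaldehyde-derived iminium ion, then elimination of the amine); the buffered amine salt is not basic enough to remove C2–H, and the product has no α-hydrogen, so it cannot enolise further.

## Compound list

1 | methyl 5-acetyl-2-hydroxybenzoate | COC(=O)c1cc(C(C)=O)ccc1O | starting material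
2 | prop-2-en-1-yl bromoacetate | C=CCOC(=O)CBr | starting material
3 | methyl 5-acetyl-2-[2-oxo-2-(prop-2-en-1-yloxy)ethoxy]benzoate | COC(=O)c1cc(C(C)=O)ccc1OCC(=O)OCC=C | intermediate
4 | prop-2-en-1-yl 5-acetyl-3-hydroxy-1-benzofuran-2-carboxylate | C=CCOC(=O)c1oc2ccc(C(C)=O)cc2c1O | intermediate
5 | (±)-5-acetyl-2-(prop-2-en-1-yl)-1-benzofuran-3(2H)-one | C=CCC1Oc2ccc(C(C)=O)cc2C1=O | intermediate
6 | 1-[(2R,3R)-3-hydroxy-2-(prop-2-en-1-yl)-2,3-dihydro-1-benzofuran-5-yl]ethan-1-one | C=CC[C@H]1Oc2ccc(C(C)=O)cc2[C@H]1O | intermediate
7 | (2R,3R)-5-[(1S)-1-hydroxyethyl]-2-(prop-2-en-1-yl)-2,3-dihydro-1-benzofuran-3-ol | C=CC[C@H]1Oc2ccc([C@H](C)O)cc2[C@H]1O | intermediate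
8 | (1S)-1-[(2R,3R)-3-hydroxy-2-(prop-2-en-1-yl)-2,3-dihydro-1-benzofuran-5-yl]ethyl acetate | C=CC[C@H]1Oc2ccc([C@H](C)OC(C)=O)cc2[C@H]1O | intermediate
9 | (2R,3R)-5-[(1S)-1-(acetyloxy)ethyl]-2-(prop-2-en-1-yl)-2,3-dihydro-1-benzofuran-3-yl 3-methylbutanoate | C=CC[C@H]1Oc2ccc([C@H](C)OC(C)=O)cc2[C@H]1OC(=O)CC(C)C | intermediate
10 | 1,2,4-trioxolane (secondary ozonide) of 9, 3-substituted by the dihydrobenzofuran-2-ylmethyl group | C1(C[C@H]2Oc3ccc([C@H](C)OC(C)=O)cc3[C@H]2OC(=O)CC(C)C)OCOO1 | intermediate
11 | (2R,3R)-5-[(1S)-1-(acetyloxy)ethyl]-2-(2-oxoethyl)-2,3-dihydro-1-benzofuran-3-yl 3-methylbutanoate | O=CC[C@H]1Oc2ccc([C@H](C)OC(C)=O)cc2[C@H]1OC(=O)CC(C)C | intermediate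
12 | (2R,3R)-5-[(1S)-1-(acetyloxy)ethyl]-2-(3-oxoprop-1-en-2-yl)-2,3-dihydro-1-benzofuran-3-yl 3-methylbutanoate | C=C(C=O)[C@H]1Oc2ccc([C@H](C)OC(C)=O)cc2[C@H]1OC(=O)CC(C)C | target

## Step count and least certain steps

Total: 8 steps. Longest linear sequence: 8 steps (from 1).

Step 4 (key step). The deactivated para-alkoxyaryl methyl ketone may need longer or warmer conditions than the benzofuranone. Prolonged exposure could then let reduction of the (2S)-ketone compete with epimerisation, or leave mixtures of mono- and di-reduced material, eroding the cis selectivity. Fallback: the two reductions are decoupled and the acyl groups are introduced between them. From 5, the transfer hydrogenation is run at room temperature and stopped once the ring carbonyl has reacted, and hydroxy ketone 6 is isolated. Acylation with 3-methylbutanoic anhydride/DMAP gives (2R,3R)-5-acetyl-2-(prop-2-en-1-yl)-2,3-dihydro-1-benzofuran-3-yl 3-methylbutanoate F1. A second transfer hydrogenation of the acetyl group with the same catalyst at 40 °C gives (2R,3R)-5-[(1S)-1-hydroxyethyl]-2-(prop-2-en-1-yl)-2,3-dihydro-1-benzofuran-3-yl 3-methylbutanoate F2. Acetylation of F2 returns to the route at 9, and steps 5 and 6 are not needed.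

Step 3. Allyl transfer between molecules may occur, because both 4 and 5 are acidic; this would give double allylation together with non-allylated ketone, or attack at oxygen. Fallback: a methyl ester series in which C2 becomes quaternary before decarboxylation, so that only one allyl group can enter. From 1, etherification with methyl bromoacetate (K2CO3) gives methyl 5-acetyl-2-(2-methoxy-2-oxoethoxy)benzoate F3. Dieckmann condensation (t-BuOK) gives methyl 5-acetyl-3-hydroxy-1-benzofuran-2-carboxylate F4. Intermolecular Tsuji–Trost allylation (allyl methyl carbonate, Pd(PPh3)4) gives methyl 5-acetyl-3-oxo-2-(prop-2-en-1-yl)-2,3-dihydro-1-benzofuran-2-carboxylate F5. Krapcho demethoxycarbonylation (LiCl, wet DMSO, heat) returns to the route at 5.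

Step 5. Site selectivity between the two secondary benzylic hydroxyls may be lost, giving the diacetate or the C3 acetate. Fallback: the C3 hydroxyl is masked through the neighbouring allyl group. From 7, iodoetherification (I2, NaHCO3, MeCN, 0 °C) engages only the C3–OH, which is cis to the allyl group, and gives the cis-fused iodo ether (1S)-1-[(3aR,8bR)-2-(iodomethyl)-2,3,3a,8b-tetrahydrofuro[3,2-b][1]benzofuran-7-yl]ethan-1-ol F6. Acetylation of its only hydroxyl gives the acetate F7. Reductive β-elimination with Zn in AcOH/EtOH reopens the ether to the alkene and the free C3–OH, returning to the route at 8.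

Step 8. The enamine or enol of 11 may expel the aryloxide O1 (retro-oxa-Michael ring opening) and re-close, which would epimerise C2 and expose an ortho-hydroxybenzylic ester. Fallback: a stepwise Mannich sequence without free amine, finished by a neutral syn-elimination. From 11, reaction with Eschenmoser's salt (CH2=NMe2+ I−) in MeCN without added base gives the Mannich base (2R,3R)-5-[(1S)-1-(acetyloxy)ethyl]-2-[3-(dimethylamino)-1-oxopropan-2-yl]-2,3-dihydro-1-benzofuran-3-yl 3-methylbutanoate F8. Oxidation with mCPBA at low temperature gives the N-oxide F9. Cope elimination on warming returns to the route at 12.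

## Further compounds

F1 | step 4 | (2R,3R)-5-acetyl-2-(prop-2-en-1-yl)-2,3-dihydro-1-benzofuran-3-yl 3-methylbutanoate | C=CC[C@H]1Oc2ccc(C(C)=O)cc2[C@H]1OC(=O)CC(C)C
F2 | step 4 | (2R,3R)-5-[(1S)-1-hydroxyethyl]-2-(prop-2-en-1-yl)-2,3-dihydro-1-benzofuran-3-yl 3-methylbutanoate | C=CC[C@H]1Oc2ccc([C@H](C)O)cc2[C@H]1OC(=O)CC(C)C
F3 | step 3 | methyl 5-acetyl-2-(2-methoxy-2-oxoethoxy)benzoate | COC(=O)COc1ccc(C(C)=O)cc1C(=O)OC
F4 | step 3 | methyl 5-acetyl-3-hydroxy-1-benzofuran-2-carboxylate | COC(=O)c1oc2ccc(C(C)=O)cc2c1O
F5 | step 3 | methyl 5-acetyl-3-oxo-2-(prop-2-en-1-yl)-2,3-dihydro-1-benzofuran-2-carboxylate (racemic) | C=CCC1(C(=O)OC)Oc2ccc(C(C)=O)cc2C1=O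
F6 | step 5 | (1S)-1-[(3aR,8bR)-2-(iodomethyl)-2,3,3a,8b-tetrahydrofuro[3,2-b][1]benzofuran-7-yl]ethan-1-ol (configuration at C2 of the new ring not controlled) | ICC1C[C@H]2Oc3ccc([C@H](C)O)cc3[C@H]2O1
F7 | step 5 | (1S)-1-[(3aR,8bR)-2-(iodomethyl)-2,3,3a,8b-tetrahydrofuro[3,2-b][1]benzofuran-7-yl]ethyl acetate | ICC1C[C@H]2Oc3ccc([C@H](C)OC(C)=O)cc3[C@H]2O1
F8 | step 8 | (2R,3R)-5-[(1S)-1-(acetyloxy)ethyl]-2-[3-(dimethylamino)-1-oxopropan-2-yl]-2,3-dihydro-1-benzofuran-3-yl 3-methylbutanoate | CN(C)CC(C=O)[C@H]1Oc2ccc([C@H](C)OC(C)=O)cc2[C@H]1OC(=O)CC(C)C
F9 | step 8 | N-oxide of F8 | C[N+](C)([O-])CC(C=O)[C@H]1Oc2ccc([C@H](C)OC(C)=O)cc2[C@H]1OC(=O)CC(C)C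
A1 | alternative 1 | 4-[(1S)-1-(acetyloxy)ethyl]-2-[(2R,3S)-3-(prop-1-en-2-yl)oxiran-2-yl]phenol (cis epoxide) | C=C(C)[C@@H]1O[C@@H]1c1cc([C@H](C)OC(C)=O)ccc1O
A2 | alternative 1 | (1S)-1-[(2R,3R)-3-hydroxy-2-(prop-1-en-2-yl)-2,3-dihydro-1-benzofuran-5-yl]ethyl acetate | C=C(C)[C@H]1Oc2ccc([C@H](C)OC(C)=O)cc2[C@H]1O
A3 | alternative 1 | (2R,3R)-5-[(1S)-1-(acetyloxy)ethyl]-2-(prop-1-en-2-yl)-2,3-dihydro-1-benzofuran-3-yl 3-methylbutanoate | C=C(C)[C@H]1Oc2ccc([C@H](C)OC(C)=O)cc2[C@H]1OC(=O)CC(C)C
A4 | alternative 2 | (3R,4R)-6-[(1S)-1-(acetyloxy)ethyl]-3-hydroxy-2,2-dimethyl-3,4-dihydro-2H-chromen-4-yl 3-methylbutanoate | CC1(C)Oc2ccc([C@H](C)OC(C)=O)cc2[C@@H](OC(=O)CC(C)C)[C@H]1O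
A5 | alternative 3 | (1S)-1-[3-formyl-4-{[(1Z)-2-methyl-3-(tributylstannyl)prop-1-en-1-yl]oxy}phenyl]ethyl acetate | O=Cc1cc([C@H](C)OC(C)=O)ccc1O/C=C(/C)C[Sn](CCCC)(CCCC)CCCC
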